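**Retrosynthetic overview**

1. Atom labels: C1 = bridgehead carrying lactone oxygen O2 and the acyl carbonyl C9, C3 = lactone carbonyl, C4 = prenylated bridgehead, C5 = ring CH2, C6 = ring CH bearing prenyl, C7 = CMe2, C8 = bridging ketone, C10 = CH(Me)Et. The lactone ring (C1–O2–C3–C4–C8) is closed last, by oxidative C1–O2 bond formation from a C4 tert-butyl ester onto the diketone carbon C1.
2. The quaternary C4 comes from two successive dianion γ-functionalizations of a 2-acyl-3,3-dimethyl-4-prenylcyclohexanone: prenyl first, then CO2tBu trans to the C6 prenyl group.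
3. The six-membered carbocycle C1–C7–C6–C5–C4–C8 is formed first, by making the C1–C7 bond: a cobalt-hydride Markovnikov hydroalkylation of an open-chain β-diketone that carries an isopropenyl group.
4. Feature on which the plan rests: the CMe2 carbon C7 next to the prenyl-bearing stereocentre C6 in that carbocycle is the isopropenyl-bearing carbon of (R)-limonene. Cutting limonene's ring alkene and rejoining its methyl carbon (future C1) to the isopropenyl carbon (C7) reuses all ten carbons: ring atoms C8, C1, C7, C6, C5, C4, both C7 methyls and the first two carbons of the C6 prenyl group.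
5. The open-chain diketone follows from limonene by epoxidation, periodate cleavage, Wittig olefination and Claisen acylation with the (R)-2-methylbutanoyl imidazolide.

Key step: step 6

Remark on the chemistry: (R)-2-methylbutanoic acid is assumed to be purchasable in high enantiomeric purity. β-Diketones are drawn as one enol tautomer, so C1 is not a defined stereocentre before step 9.

**Route**

Step 1
Reactants: 1 (R)-(+)-limonene
Product: 2 (4R)-limonene 1,2-oxide (cis/trans mixture at the oxirane)
Conditions: mCPBA (1.0 equiv), NaHCO3, CH2Cl2, 0 °C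
Reagents that add atoms: mCPBA, O=C(OO)c1cccc(Cl)c1
Why: Prilezhaev epoxidation is selective for the electron-richer trisubstituted ring alkene over the 1,1-disubstituted isopropenyl group; the oxirane configuration is irrelevant because both carbons become carbonyls, and the limonene stereocentre (future C6) is untouched.

Step 2
Reactants: 2 (4R)-limonene 1,2-oxide
Product: 4 (3R)-6-oxo-3-(prop-1-en-2-yl)heptanal, via trans-diol 3 (not isolated)
Conditions: H5IO6 (1.1 equiv), THF/H2O, 0 °C to rt
Reagents that add atoms: water, O
Why: Periodic acid opens the epoxide to the diol and cleaves it in the same flask (Malaprade glycol cleavage); the stereocentre is not alpha to either new carbonyl and cannot epimerize.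

Step 3
Reactants: 4 (3R)-6-oxo-3-(prop-1-en-2-yl)heptanal; 5 isopropyltriphenylphosphonium iodide
Product: 7 (5R)-8-methyl-5-(prop-1-en-2-yl)non-7-en-2-one, via ylide 6 (not isolated)
Conditions: 5 (1.1 equiv), n-BuLi (1.05 equiv), THF, 0 °C; then 4, −78 °C to 0 °C
Reagents that add atoms: isopropyltriphenylphosphonium iodide (5), CC(C)[P+](c1ccccc1)(c1ccccc1)c1ccccc1.[I-]
Why: Wittig olefination with the unstabilized isopropylidene ylide at low temperature is much faster at the aldehyde than at the methyl ketone and builds the C6 prenyl group.

Step 4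
Reactants: 8 (R)-2-methylbutanoic acid
Product: 9 1-[(2R)-2-methylbutanoyl]-1H-imidazole
Conditions: CDI (1.05 equiv), THF, rt; used directly after CO2 evolution stops
Reagents that add atoms: 1,1'-carbonyldiimidazole, O=C(n1ccnc1)n1ccnc1
Why: Carbonyldiimidazole activation gives the acyl imidazolide under neutral conditions, with no base present that could enolize the alpha stereocentre (future C10).

Step 5
Reactants: 7 (5R)-8-methyl-5-(prop-1-en-2-yl)non-7-en-2-one; 9 1-[(2R)-2-methylbutanoyl]-1H-imidazole
Product: 11 (3R,9R)-3,12-dimethyl-9-(prop-1-en-2-yl)tridec-11-ene-4,6-dione, via lithium enolate 10 (not isolated)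
Conditions: 7 (2.0 equiv), LDA (LiN(iPr)2, 2.0 equiv), THF, −78 °C; then 9 (1.0 equiv), −78 °C; aq. NH4Cl; excess 7 recovered
Reagents that add atoms: 1-[(2R)-2-methylbutanoyl]-1H-imidazole (9), CC[C@@H](C)C(=O)n1ccnc1
Why: Crossed Claisen acylation of the kinetic methyl-side lithium enolate by the imidazolide; the second equivalent of enolate converts the product into its diketonate, which protects it from further attack and should keep the C10 centre from enolizing.

Step 6
Reactants: 11 (3R,9R)-3,12-dimethyl-9-(prop-1-en-2-yl)tridec-11-ene-4,6-dione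
Product: 12 (4R)-3,3-dimethyl-2-[(2R)-2-methylbutanoyl]-4-(3-methylbut-2-en-1-yl)cyclohexan-1-one (enol tautomer drawn)
Conditions: Co(salen) complex [N,N′-bis(3,5-di-tert-butylsalicylidene)-1,2-cyclohexanediaminato]cobalt (divalent cobalt, 5 mol %), N-fluoro-2,4,6-trimethylpyridinium triflate (1.5 equiv), PhSiH3 (1.5 equiv), PhCF3, 0.02 M, 0 °C to rt, argon
Reagents that add atoms: none
Why: Proposed new method: the cobalt hydride formed from the divalent cobalt salen complex, the N-fluoropyridinium oxidant and PhSiH3 transfers a hydrogen atom to the CH2 terminus of the isopropenyl group, the tertiary C7 radical is captured by cobalt and oxidized to an alkyl complex of tetravalent cobalt that acts as a C7 cation equivalent, and the enol carbon C1 of the β-diketone displaces cobalt to form the C1–C7 bond. The closest known reactions are the cobalt–salen hydrogen-atom-transfer/radical–polar crossover hydroalkoxylations and hydroarylations of unactivated 1,1-disubstituted alkenes and, on the purely ionic side, the acid-promoted cation–enol (Conia-ene-type) cyclization of β-dicarbonyl compounds; using a 1,3-diketone enol carbon as the nucleophile in the cobalt manifold is the extension. The cyclohexanone ring closes in a 6-exo mode with respect to the former alkene (6-(enolexo)-exo-tet at C7) through a chair with the C6 prenyl group equatorial. No stereocentre is created, since C7 carries two methyl groups, C1 ends enolized and C6 is not involved. The step needs chemoselectivity for the isopropenyl over the prenyl alkene, which the preference of cobalt hydrides for less hindered 1,1-disubstituted alkenes should secure, and carbon over oxygen capture, which the soft enol carbon and the irreversible re-enolization of the product should favour; the weakly electrophilic trimethylpyridinium oxidant and the absence of free strong acid keep the enol from being fluorinated and the prenyl group out of cation–olefin chemistry.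

Step 7
Reactants: 12 (4R)-3,3-dimethyl-2-[(2R)-2-methylbutanoyl]-4-(3-methylbut-2-en-1-yl)cyclohexan-1-one; 13 prenyl bromide
Product: 15 (4S,6RS)-3,3-dimethyl-2-[(2R)-2-methylbutanoyl]-4,6-bis(3-methylbut-2-en-1-yl)cyclohexan-1-one (C4 epimers in the atom labels of the overview), via dilithium dianion 14 (not isolated)
Conditions: LDA (2.3 equiv), THF, −78 °C to 0 °C; then 13 (1.1 equiv), −78 °C to −20 °C; aq. NH4Cl
Reagents that add atoms: prenyl bromide (13), CC(C)=CCBr
Why: γ-Alkylation of a β-diketone dianion: the second deprotonation should occur at the ring CH2 (C4) and not at the C10 methine, whose enolization would force a substituent into allylic strain with the C7 methyl groups, and the more basic C4 carbanion is alkylated by SN2; the C4 configuration formed here is erased in step 8.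

Step 8
Reactants: 15 (4S,6RS)-3,3-dimethyl-2-[(2R)-2-methylbutanoyl]-4,6-bis(3-methylbut-2-en-1-yl)cyclohexan-1-one; 16 di-tert-butyl dicarbonate
Product: 18 tert-butyl (1S,5S)-4,4-dimethyl-3-[(2R)-2-methylbutanoyl]-1,5-bis(3-methylbut-2-en-1-yl)-2-oxocyclohexane-1-carboxylate, via dilithium dianion 17 (not isolated)
Conditions: LDA (2.5 equiv), THF, −78 °C to −20 °C; then 16 (1.2 equiv), −78 °C; aq. NH4Cl
Reagents that add atoms: di-tert-butyl dicarbonate (16), CC(C)(C)OC(=O)OC(=O)OC(C)(C)C
Why: γ-Acylation of the β-diketone dianion at carbon C4; the electrophile should enter axially through a chair-like transition state on the face of the axial C6–H, trans to the equatorial C6 prenyl group and away from the axial C7 methyl group, which places the C4 prenyl group cis to the C6 prenyl group.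

Step 9
Reactants: 18 tert-butyl (1S,5S)-4,4-dimethyl-3-[(2R)-2-methylbutanoyl]-1,5-bis(3-methylbut-2-en-1-yl)-2-oxocyclohexane-1-carboxylate
Product: 19 (1S,3S,5S)-4,4-dimethyl-5-[(2R)-2-methylbutanoyl]-1,3-bis(3-methylbut-2-en-1-yl)-6-oxabicyclo[3.2.1]octane-7,8-dione
Conditions: PhI(OAc)2 (1.2 equiv), MeCN, 0 °C to rt
Reagents that add atoms: none
Why: Hypervalent-iodine α-oxygenation of a 1,3-dicarbonyl compound run as an oxylactonization: the diketone enol binds trivalent iodine, the carbonyl oxygen of the axial C4 ester displaces iodobenzene at C1 on the face it occupies, and the tert-butyl oxonium ion loses isobutene, so the C1 configuration is dictated by C4 because the two-atom bridge can only span cis.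

**Compound list**

1 | (R)-(+)-limonene | CC1=CC[C@@H](CC1)C(C)=C | starting material
2 | (4R)-limonene 1,2-oxide (cis/trans mixture at the oxirane) | CC12OC1C[C@@H](CC2)C(C)=C | intermediate
3 | (4R)-p-menth-8-ene-1,2-diol (trans-diol, not isolated) | CC1(O)C(O)C[C@@H](CC1)C(C)=C | intermediate
4 | (3R)-6-oxo-3-(prop-1-en-2-yl)heptanal | O=CC[C@@H](CCC(C)=O)C(C)=C | intermediate
5 | isopropyltriphenylphosphonium iodide | CC(C)[P+](c1ccccc1)(c1ccccc1)c1ccccc1.[I-] | starting material
6 | isopropylidenetriphenylphosphorane (not isolated) | CC(C)=P(c1ccccc1)(c1ccccc1)c1ccccc1 | intermediate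
7 | (5R)-8-methyl-5-(prop-1-en-2-yl)non-7-en-2-one | CC(C)=CC[C@@H](CCC(C)=O)C(C)=C | intermediate
8 | (R)-2-methylbutanoic acid | CC[C@@H](C)C(=O)O | starting material
9 | 1-[(2R)-2-methylbutanoyl]-1H-imidazole | CC[C@@H](C)C(=O)n1ccnc1 | intermediate
10 | lithium (5R)-8-methyl-5-(prop-1-en-2-yl)nona-1,7-dien-2-olate (not isolated) | [Li+].[O-]C(=C)CC[C@H](CC=C(C)C)C(C)=C | intermediate
11 | (3R,9R)-3,12-dimethyl-9-(prop-1-en-2-yl)tridec-11-ene-4,6-dione | CC[C@@H](C)C(=O)CC(=O)CC[C@H](CC=C(C)C)C(C)=C | intermediate
12 | (4R)-3,3-dimethyl-2-[(2R)-2-methylbutanoyl]-4-(3-methylbut-2-en-1-yl)cyclohexan-1-one (enol drawn) | CC[C@@H](C)C(=O)C1=C(O)CC[C@H](CC=C(C)C)C1(C)C | intermediate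
13 | prenyl bromide | CC(C)=CCBr | starting material
14 | dilithium dianion of 12 (not isolated) | [Li+].[Li+].CC[C@@H](C)C([O-])=C1C([O-])=CC[C@H](CC=C(C)C)C1(C)C | intermediate
15 | (4S,6RS)-3,3-dimethyl-2-[(2R)-2-methylbutanoyl]-4,6-bis(3-methylbut-2-en-1-yl)cyclohexan-1-one (enol drawn) | CC[C@@H](C)C(=O)C1=C(O)C(CC=C(C)C)C[C@H](CC=C(C)C)C1(C)C | intermediate
16 | di-tert-butyl dicarbonate | CC(C)(C)OC(=O)OC(=O)OC(C)(C)C | starting material
17 | dilithium dianion of 15 (not isolated) | [Li+].[Li+].CC[C@@H](C)C([O-])=C1C([O-])=C(CC=C(C)C)C[C@H](CC=C(C)C)C1(C)C | intermediate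
18 | tert-butyl (1S,5S)-4,4-dimethyl-3-[(2R)-2-methylbutanoyl]-1,5-bis(3-methylbut-2-en-1-yl)-2-oxocyclohexane-1-carboxylate (enol drawn) | CC[C@@H](C)C(=O)C1=C(O)[C@@](CC=C(C)C)(C(=O)OC(C)(C)C)C[C@H](CC=C(C)C)C1(C)C | intermediate
19 | (1S,3S,5S)-4,4-dimethyl-5-[(2R)-2-methylbutanoyl]-1,3-bis(3-methylbut-2-en-1-yl)-6-oxabicyclo[3.2.1]octane-7,8-dione | CC[C@@H](C)C(=O)[C@@]12OC(=O)[C@@](CC=C(C)C)(C[C@H](CC=C(C)C)C1(C)C)C2=O | target

**Step count**

Total: 9 steps. Longest linear sequence: 8 steps (1, 2, 3, 5, 6, 7, 8, 9 from limonene).

**Steps most likely to fail**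

Step 6 (proposed new method). Hydrogen-atom transfer could go to the prenyl alkene, the C7 cation equivalent could be captured on the enol oxygen or lose a proton to give isomerized alkenes, or the enol could be fluorinated by the oxidant. The fallback uses the established acid-promoted cation–enol cyclization on a substrate in which the acid-sensitive prenyl alkene does not yet exist; it sets out from 4 and comes back at 12. Aldehyde 4 would be methylenated with Ph3P=CH2 (from Ph3PCH3Br and KN(SiMe3)2, THF, −78 °C) to (5R)-5-(prop-1-en-2-yl)oct-7-en-2-one F1. Its kinetic lithium enolate would be acylated with 9 as in step 5 to (3R,9R)-3-methyl-9-(prop-1-en-2-yl)dodec-11-ene-4,6-dione F2. SnCl4 in CH2Cl2 at 0 °C would then close the C1–C7 bond, since only the isopropenyl group gives a tertiary cation and the monosubstituted alkene is not protonated, to give (4R)-3,3-dimethyl-2-[(2R)-2-methylbutanoyl]-4-(prop-2-en-1-yl)cyclohexan-1-one F3. Cross-metathesis of F3 with excess 2-methyl-2-butene and second-generation Hoveyda–Grubbs catalyst RuCl2(H2IMes)(=CH-C6H4-2-OiPr) in CH2Cl2 at 40 °C would convert allyl into prenyl and deliver 12.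

Step 8. The hindered, fully substituted dianion carbon C4 could be acylated on oxygen or on the face cis to the C6 prenyl group, and deprotonation at C10 could compete and erode its configuration. The fallback reverses the order of the two C4 substituents and lets a catalyst choose the face; it sets out from 12 and comes back at 18. Dianion 14 would be acylated with 16 at the secondary C4 carbanion, where C-acylation is easy and C10 is not at risk, to give tert-butyl (5S)-4,4-dimethyl-3-[(2R)-2-methylbutanoyl]-5-(3-methylbut-2-en-1-yl)-2-oxocyclohexane-1-carboxylate F4. Its acidic C4–H would then be prenylated under Tsuji–Trost conditions without strong base (prenyl methyl carbonate, Pd2(dba)3 as zerovalent palladium source, a chiral trans-1,2-diaminocyclohexane-derived bis(2-diphenylphosphinobenzamide) ligand, THF, rt). The ligand enantiomer would be chosen so that the prenyl group is delivered cis to the C6 prenyl group, giving 18; this has to override the substrate's own preference for attack trans to the C6 prenyl group.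

Step 9. One-electron oxidation of the diketone followed by radical cyclization onto a prenyl alkene, or intermolecular acetoxylation at C1, could outrun participation of the neutral ester. The fallback replaces the ester by a carboxylate, which binds trivalent iodine first and delivers oxygen to C1 within the same complex; it sets out from 18 and comes back at 19. The tert-butyl ester would be cleaved without protic acid (ZnBr2, CH2Cl2, rt, cold phosphate-buffer work-up) to (1S,5S)-4,4-dimethyl-3-[(2R)-2-methylbutanoyl]-1,5-bis(3-methylbut-2-en-1-yl)-2-oxocyclohexane-1-carboxylic acid F5, kept cold to avoid decarboxylation. The keto acid would then be closed by the established oxylactonization of keto acids with PhI(OH)OTs (CH2Cl2, 0 °C) to 19.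

**Further compounds**

F1 | step 6 | (5R)-5-(prop-1-en-2-yl)oct-7-en-2-one | C=CC[C@@H](CCC(C)=O)C(C)=C
F2 | step 6 | (3R,9R)-3-methyl-9-(prop-1-en-2-yl)dodec-11-ene-4,6-dione | CC[C@@H](C)C(=O)CC(=O)CC[C@H](CC=C)C(C)=C
F3 | step 6 | (4R)-3,3-dimethyl-2-[(2R)-2-methylbutanoyl]-4-(prop-2-en-1-yl)cyclohexan-1-one (enol drawn) | CC[C@@H](C)C(=O)C1=C(O)CC[C@H](CC=C)C1(C)C
F4 | step 8 | tert-butyl (5S)-4,4-dimethyl-3-[(2R)-2-methylbutanoyl]-5-(3-methylbut-2-en-1-yl)-2-oxocyclohexane-1-carboxylate (enol drawn, C1 epimers) | CC[C@@H](C)C(=O)C1=C(O)C(C(=O)OC(C)(C)C)C[C@H](CC=C(C)C)C1(C)C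
F5 | step 9 | (1S,5S)-4,4-dimethyl-3-[(2R)-2-methylbutanoyl]-1,5-bis(3-methylbut-2-en-1-yl)-2-oxocyclohexane-1-carboxylic acid (enol drawn) | CC[C@@H](C)C(=O)C1=C(O)[C@@](CC=C(C)C)(C(=O)O)C[C@H](CC=C(C)C)C1(C)C
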